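**Retrosynthetic overview**
1. Endgame: C13 comes from Horner–Wadsworth–Emmons methylenation of an α-phosphono 6,12-lactone. C4(OH)–C15H2OH comes from osmylation of a C4=C15 methylene group, the angelate is put on C8–OH, and C6–O comes from a bottom-face C5–C6 oxirane.
2. The C3–O and C8–O bonds replace, with retention, the two C–C bonds of a one-carbon carbonyl bridge (Baeyer–Villiger, methyl ketone, second Baeyer–Villiger). C7–C11 is made by Tsuji–Trost opening of a C4–C5 vinyl oxirane while the bicycle is still rigid.
3. Feature used: in the ten-membered ring, C3 and C8 are 1,6-related, carry oxygen on the same face and flank the cis C1–C10 unit. A carbonyl carbon between them makes the ring the periphery of a bicyclo[4.4.1]undecane, which is tropone plus isoprene by (6+4) cycloaddition (bonds C2–C3 and C8–C9).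
4. The adduct is mirror-symmetric except for C14. A chiral dioxirane reads C1=C10 (resolution and oxirane in one step), and a chiral Mn(salen) catalyst then tells C4=C5 from C6=C7.
5. Ring order: both seven-membered rings in step 1 (ring A: bridge, C3, C2, C1, C10, C9, C8; ring B: bridge, C3, C4, C5, C6, C7, C8), the C1–C10 oxirane in step 2, the ten-membered ring freed in step 7, the γ-lactone in step 13.

Key step: step 1

Remark: germacrane numbering is used throughout. "Top" is the face of the ten-membered ring that carries the carbonyl bridge in 3, and "bottom" is the other face. C11 in 7–25 is a mixture of epimers that step 19 erases.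

Step 1
Reactants: 1 tropone; 2 isoprene
Product: 3 (±)-8-methylbicyclo[4.4.1]undeca-2,4,8-trien-11-one (bridgeheads C3 and C8, diene C4–C7, cis alkene C1=C10, methyl C14 on C10)
Conditions: isoprene (excess), BHT, toluene, sealed tube, 130 °C
Reagents that add atoms: none
Why: This is a concerted, thermally allowed [π6s+π4s] cycloaddition in which tropone reacts through its six ring CH carbons and s-cis isoprene through its four diene carbons, the diene termini (C2, C9) bonding to the two carbons next to the carbonyl (C3, C8). The closest known reaction type is the thermal higher-order cycloaddition of tropone with simple 1,3-dienes. Ring A (seven-membered), and with it the ten-membered periphery, closes through the two new σ bonds in one intermolecular suprafacial–suprafacial event, and the tropone carbocycle becomes ring B, the second seven-membered ring of the bicycle. C3 and C8 are the only new stereocentres; both bonds form on one face of tropone, so the bridge is necessarily cis, and with no chiral element present 3 is racemic. The selectivity needed is periselectivity for (6+4) over (4+2), which the exo transition state (C1 and C10 turned away from the triene, no repulsive secondary overlap) secures, helped by excess diene and a radical inhibitor, and the new alkene is cis by ring size. Regiochemistry does not arise, because the two orientations of isoprene on symmetric tropone give the two enantiomers of one compound.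

Step 2
Reactants: 3 racemic trienone
Product: 4 (1R,10S)-1,10-epoxy dienone (8,9-epoxy-8-methylbicyclo[4.4.1]undeca-2,4-dien-11-one, oxirane O on the top face, i.e. on the side of ring A away from the diene bridge), single enantiomer
Conditions: D-fructose-derived Shi ketone (0.3 equiv), Oxone (2KHSO5·KHSO4·K2SO4, 0.5 equiv KHSO5), K2CO3, Na2B4O7/Na2EDTA buffer, Bu4NHSO4, MeCN–(MeO)2CH2–H2O, 0 °C, stopped below half conversion
Reagents that add atoms: Oxone (potassium peroxymonosulfate), [K+].[O-]S(=O)(=O)OO
Why: This is a Shi asymmetric epoxidation run as a kinetic resolution: the electron-rich trisubstituted C1=C10 alkene reacts before the diene, only the face of ring A that looks away from the diene bridge is open in its chair form, and the dioxirane from the D-fructose-derived ketone (whose spiro transition state oxidises 1-substituted cycloalkenes in the sense needed here) finds its preferred enantioface on that open side only in the wanted enantiomer, so C1 and C10 are set and the mirror-image half of 3 stays an alkene and is removed by chromatography.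

Step 3
Reactants: 4 epoxy dienone
Product: 5 1,10:4,5-diepoxy enone ((4S,5R)-oxirane on the top face, C6=C7 retained, bridge ketone intact)
Conditions: (R,R)-Mn(salen)Cl [salen = N,N'-bis(3,5-di-tert-butylsalicylidene)-1,2-cyclohexanediamine dianion] (5 mol %), 4-phenylpyridine N-oxide, aq NaOCl (pH 11.3), CH2Cl2, 0 °C
Reagents that add atoms: sodium hypochlorite, [Na+].[O-]Cl
Why: This is a Jacobsen–Katsuki epoxidation of a cis-disubstituted conjugated diene: only the top face of ring B (anti to ring A) is open, on that face C4=C5 and C6=C7 present mirror-image enantiofaces, and the (R,R) catalyst, which oxidises indene-type cis alkenes in the (1R,2S) sense, should therefore pick C4=C5, setting C4 and C5 and breaking the near-symmetry of the core.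

Step 4
Reactants: 5 vinyl oxirane; 6 triethyl phosphonoacetate
Product: 7 bicyclic allylic alcohol (C4–OH top, cis C5=C6, C7–CH[P(O)(OEt)2]CO2Et top, bridge ketone and 1,10-oxirane intact)
Conditions: Pd2(dba)3·CHCl3 (2.5 mol %), P(OiPr)3, THF, rt
Reagents that add atoms: none
Why: This is a Tsuji–Trost alkylation under neutral conditions: zerovalent palladium ionises the allylic C5–O bond anti to oxygen, the freed C4 alkoxide deprotonates 6, and the stabilised carbanion attacks the π-allyl terminus remote from the alkoxide (C7) anti to the metal on the open top face, so the double inversion places C11 on the top face of C7, cis to C4–OH, as in the cis-1,4 openings of cycloheptadiene monoepoxide.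

Step 5
Reactants: 7 allylic alcohol
Product: 8 C4 triethylsilyl ether of 7
Conditions: Et3SiCl, imidazole, CH2Cl2, 0 °C
Reagents that add atoms: chlorotriethylsilane, CC[Si](Cl)(CC)CC
Why: This is a standard silylation under weakly basic conditions that caps the β-hydroxy ketone before it can suffer retro-aldol cleavage, and no stereocentre is touched.

Step 6
Reactants: 8 bridged ketone
Product: 9 bridged lactone (bicyclo[4.4.2] frame, C8–O–C(=O)–C3, O on the top face of C8)
Conditions: mCPBA, Na2HPO4, CH2Cl2, rt to 40 °C
Reagents that add atoms: 3-chloroperoxybenzoic acid, OOC(=O)c1cccc(Cl)c1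
Why: This is a Baeyer–Villiger oxidation with retention at the migrating carbon: the oxygen substituent on C4 lowers the migratory aptitude of the adjacent bridgehead C3 by induction (the known behaviour of ketones on a one-carbon bridge that carry a β-oxygen group), so C8 should move to oxygen, while C5=C6 is deactivated by two allylic electron-poor groups and screened by the two axial top-face substituents and by ring A below.

Step 7
Reactants: 9 bridged lactone
Product: 10 ten-membered hydroxy Weinreb amide (C8–OH top, C3–C(=O)N(OMe)Me top)
Conditions: MeNH(OMe)·HCl, iPrMgCl, THF, −20 to 0 °C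
Reagents that add atoms: N,O-dimethylhydroxylamine hydrochloride, CNOC.Cl
Why: This is a Weinreb aminolysis with the magnesium amide: the acidic C11–H is removed first, which masks the side-chain ester as its enolate, so only the lactone carbonyl is attacked, and the ten-membered ring is freed with C3 and C8 unchanged.

Step 8
Reactants: 10 hydroxy amide (used at once)
Product: 11 C8 tert-butyldimethylsilyl ether of 10
Conditions: TBSOTf, 2,6-lutidine, CH2Cl2, −78 °C
Reagents that add atoms: tert-butyldimethylsilyl triflate, CC(C)(C)[Si](C)(C)OS(=O)(=O)C(F)(F)F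
Why: Fast low-temperature silylation caps C8–OH before it can lactonise onto the cis side-chain ester, and the hindered base spares the oxirane.

Step 9
Reactants: 11 Weinreb amide
Product: 12 C3 methyl ketone (C3–C(=O)CH3 top)
Conditions: MeMgBr (excess), THF, −78 to 0 °C; aq NH4Cl
Reagents that add atoms: methylmagnesium bromide, C[Mg]Br
Why: This is a Weinreb ketone synthesis: the first equivalent again turns the phosphonoacetate into its unreactive enolate, the chelated tetrahedral adduct stops over-addition, and the mild quench leaves C3 unepimerised.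

Step 10
Reactants: 12 methyl ketone
Product: 14 C3 acetate with bottom-face C5–C6 oxirane (C3–OAc top, C4–OTES top, C8–OTBS top), via epoxy methyl ketone 13 (not isolated)
Conditions: mCPBA (excess), NaHCO3, CH2Cl2, rt
Reagents that add atoms: 3-chloroperoxybenzoic acid, OOC(=O)c1cccc(Cl)c1
Why: This is a Prilezhaev epoxidation followed by a Baeyer–Villiger oxidation in one flask: allylic strain puts H4 and H7 in the plane of the cis alkene and the ring bonds C3 and C8 on its inner face, so peripheral attack lays the oxirane trans to both top-face allylic groups (the usual outcome for medium-ring cis alkenes) and sets C6–O on the bottom face, and then secondary C3 migrates in preference to methyl with retention.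

Step 11
Reactants: 14 epoxy acetate
Product: 15 C4 alcohol (TES removed, TBS and acetate kept)
Conditions: HF·pyridine, pyridine, THF, 0 °C
Reagents that add atoms: none
Why: Buffered fluoride cleaves the triethylsilyl ether much faster than the hindered tert-butyldimethylsilyl ether without opening either oxirane, and the product is oxidised without delay to forestall acetyl migration.

Step 12
Reactants: 15 epoxy alcohol
Product: 16 α,β-epoxy ketone (C4=O, C5–C6 oxirane bottom, C3–OAc top)
Conditions: Dess–Martin periodinane, NaHCO3, CH2Cl2, 0 °C to rt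
Reagents that add atoms: none
Why: The Dess–Martin oxidation is neutral, so the α-acetoxy centre C3 and the oxiranes survive and the temporary C4 stereocentre is erased.

Step 13
Reactants: 16 epoxy ketone
Product: 18 trans-fused α-(diethoxyphosphoryl) 6,12-lactone with C4 ketone (C6–O bottom, C7–C11 top), via hydroxy ketone 17 (not isolated)
Conditions: (PhSe)2, NaBH4, EtOH, then AcOH and 16, 0 °C; crude 17, PPTS (cat.), CH2Cl2, rt
Reagents that add atoms: none
Why: This is the organoselenium reduction of an α,β-epoxy ketone (selenolate opens the oxirane at the α-carbon C5 and a second selenolate removes selenium), which gives the β-hydroxy ketone with the C6–O bond untouched and leaves the isolated oxirane and the esters alone; mild acid then closes the γ-lactone onto the activated ester.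

Step 14
Reactants: 18 keto lactone
Product: 19 C4=C15 exocyclic methylene compound
Conditions: Cp2Ti(μ-Cl)(μ-CH2)AlMe2 (Tebbe reagent), pyridine (cat.), toluene–THF, −40 to 0 °C
Reagents that add atoms: Tebbe reagent, C[Al](C)C[Ti](Cl)(C1C=CC=C1)C1C=CC=C1
Why: The Tebbe methylenation is non-basic, so neither β-elimination of the C6 lactone oxygen nor epimerisation at C3 should occur, and at low temperature the ketone reacts before the acetate and the lactone (extra reagent allows for the acidic C11–H).

Step 15
Reactants: 19 silyl ether
Product: 20 C8 alcohol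
Conditions: Bu4NF, AcOH (1:1), THF, rt
Reagents that add atoms: none
Why: Acetic-acid-buffered fluoride removes the silyl group near neutrality, so the oxirane, the allylic acetate and the trans 6,12-lactone (a stable arrangement next to a free cis 8-hydroxyl in germacranolides) are kept.

Step 16
Reactants: 20 C8 alcohol; 21 angelic acid
Product: 23 C8 angelate, via mixed anhydride 22 (not isolated)
Conditions: 21, 2,4,6-Cl3C6H2COCl, Et3N, toluene, rt; then 20, 75 °C
Reagents that add atoms: none
Why: Yamaguchi esterification without a nucleophilic catalyst is the established way to acylate hindered secondary alcohols with angelic acid without Z-to-E isomerisation, and C8–OH is the only free hydroxyl.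

Step 17
Reactants: 23 acetate angelate
Product: 24 C3 allylic alcohol (C3–OH top)
Conditions: K2CO3, MeOH, 0 °C
Reagents that add atoms: none
Why: In this transesterification the unhindered allylic acetate is cleaved far faster than the conjugated, α-branched angelate on hindered C8, while the phosphono lactone is shielded as its enolate.

Step 18
Reactants: 24 allylic alcohol
Product: 25 triol phosphono lactone (C4–OH bottom, C15H2OH top, C3–OH top)
Conditions: OsO4 (cat.), NMO, acetone–H2O, 0 °C
Reagents that add atoms: N-methylmorpholine N-oxide, C[N+]1([O-])CCOCC1; water, O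
Why: In this Upjohn dihydroxylation the electron-rich 1,1-disubstituted alkene reacts before the electron-poor angelate, and osmium attacks anti to the allylic C3 hydroxyl (the empirical rule for allylic alcohols), i.e. from the bottom face, which sets C4 with OH trans to C3–OH.

Step 19
Reactants: 25 triol phosphono lactone
Product: 26 target CNP0307250.1
Conditions: K2CO3, aq HCHO, THF, 0 °C to rt
Reagents that add atoms: formaldehyde, C=O
Why: Horner–Wadsworth–Emmons olefination of an α-phosphono γ-lactone with formaldehyde is a standard mild route to α-methylene lactones; it removes the C11 epimer mixture and tolerates the free hydroxyls, the oxirane and the angelate.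

**Compound list**
1 | tropone | O=C1C=CC=CC=C1 | starting material
2 | isoprene | C=CC(C)=C | starting material
3 | (±)-8-methylbicyclo[4.4.1]undeca-2,4,8-trien-11-one (racemic, drawn as the enantiomer carried on) | C=1C=C[C@@H](C2=O)CC=C(C)C[C@@H]2C=1 | intermediate
4 | (1R,10S)-1,10-epoxy dienone, oxirane on top face | C=1C=C[C@@H](C2=O)C[C@H]3O[C@@]3(C)C[C@@H]2C=1 | intermediate
5 | 1,10:4,5-diepoxy enone, both oxiranes on top face | C=1[C@H]4O[C@H]4[C@@H](C2=O)C[C@H]3O[C@@]3(C)C[C@@H]2C=1 | intermediate
6 | triethyl phosphonoacetate | CCOC(=O)CP(=O)(OCC)OCC | starting material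
7 | bicyclic allylic alcohol, C4–OH and C7 side chain on top face | CCOC(=O)C(P(=O)(OCC)OCC)[C@H]1/C=C\[C@@H](O)[C@@H](C2=O)C[C@H]3O[C@@]3(C)C[C@@H]21 | intermediate
8 | C4 triethylsilyl ether of 7 | CCOC(=O)C(P(=O)(OCC)OCC)[C@H]1/C=C\[C@@H](O[Si](CC)(CC)CC)[C@@H](C2=O)C[C@H]3O[C@@]3(C)C[C@@H]21 | intermediate
9 | bridged lactone C8–O–C(=O)–C3 | CCOC(=O)C(P(=O)(OCC)OCC)[C@H]1/C=C\[C@@H](O[Si](CC)(CC)CC)[C@@H](C(=O)O2)C[C@H]3O[C@@]3(C)C[C@@H]21 | intermediate
10 | ten-membered C8 alcohol, C3 Weinreb amide | CCOC(=O)C(P(=O)(OCC)OCC)[C@H]1/C=C\[C@@H](O[Si](CC)(CC)CC)[C@@H](C(=O)N(C)OC)C[C@H]2O[C@@]2(C)C[C@H]1O | intermediate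
11 | C8 tert-butyldimethylsilyl ether of 10 | CCOC(=O)C(P(=O)(OCC)OCC)[C@H]1/C=C\[C@@H](O[Si](CC)(CC)CC)[C@@H](C(=O)N(C)OC)C[C@H]2O[C@@]2(C)C[C@H]1O[Si](C)(C)C(C)(C)C | intermediate
12 | C3 methyl ketone | CCOC(=O)C(P(=O)(OCC)OCC)[C@H]1/C=C\[C@@H](O[Si](CC)(CC)CC)[C@@H](C(C)=O)C[C@H]2O[C@@]2(C)C[C@H]1O[Si](C)(C)C(C)(C)C | intermediate
13 | epoxy methyl ketone, C5–C6 oxirane on bottom face | CCOC(=O)C(P(=O)(OCC)OCC)[C@H]1[C@@H]3O[C@@H]3[C@@H](O[Si](CC)(CC)CC)[C@@H](C(C)=O)C[C@H]2O[C@@]2(C)C[C@H]1O[Si](C)(C)C(C)(C)C | intermediate
14 | C3 acetate, C5–C6 oxirane on bottom face | CCOC(=O)C(P(=O)(OCC)OCC)[C@H]1[C@@H]3O[C@@H]3[C@@H](O[Si](CC)(CC)CC)[C@@H](OC(C)=O)C[C@H]2O[C@@]2(C)C[C@H]1O[Si](C)(C)C(C)(C)C | intermediate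
15 | C4 epoxy alcohol | CCOC(=O)C(P(=O)(OCC)OCC)[C@H]1[C@@H]3O[C@@H]3[C@@H](O)[C@@H](OC(C)=O)C[C@H]2O[C@@]2(C)C[C@H]1O[Si](C)(C)C(C)(C)C | intermediate
16 | C4 α,β-epoxy ketone | CCOC(=O)C(P(=O)(OCC)OCC)[C@H]1[C@@H]3O[C@@H]3C(=O)[C@@H](OC(C)=O)C[C@H]2O[C@@]2(C)C[C@H]1O[Si](C)(C)C(C)(C)C | intermediate
17 | β-hydroxy ketone, C6–OH on bottom face | CCOC(=O)C(P(=O)(OCC)OCC)[C@H]1[C@H](O)CC(=O)[C@@H](OC(C)=O)C[C@H]2O[C@@]2(C)C[C@H]1O[Si](C)(C)C(C)(C)C | intermediate
18 | trans 6,12-lactone with α-phosphonate and C4 ketone | CCOP(=O)(OCC)C1C(=O)O[C@@H]2CC(=O)[C@@H](OC(C)=O)C[C@H]3O[C@@]3(C)C[C@@H](O[Si](C)(C)C(C)(C)C)[C@@H]12 | intermediate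
19 | C4=C15 methylene lactone precursor | CCOP(=O)(OCC)C1C(=O)O[C@@H]2CC(=C)[C@@H](OC(C)=O)C[C@H]3O[C@@]3(C)C[C@@H](O[Si](C)(C)C(C)(C)C)[C@@H]12 | intermediate
20 | C8 alcohol | CCOP(=O)(OCC)C1C(=O)O[C@@H]2CC(=C)[C@@H](OC(C)=O)C[C@H]3O[C@@]3(C)C[C@@H](O)[C@@H]12 | intermediate
21 | angelic acid ((Z)-2-methylbut-2-enoic acid) | OC(=O)/C(C)=C\C | starting material
22 | angelic 2,4,6-trichlorobenzoic anhydride | O=C(OC(=O)/C(C)=C\C)c1c(Cl)cc(Cl)cc1Cl | intermediate
23 | C8 angelate, C3 acetate | CCOP(=O)(OCC)C1C(=O)O[C@@H]2CC(=C)[C@@H](OC(C)=O)C[C@H]3O[C@@]3(C)C[C@@H](OC(=O)/C(C)=C\C)[C@@H]12 | intermediate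
24 | C8 angelate, C3 allylic alcohol | CCOP(=O)(OCC)C1C(=O)O[C@@H]2CC(=C)[C@@H](O)C[C@H]3O[C@@]3(C)C[C@@H](OC(=O)/C(C)=C\C)[C@@H]12 | intermediate
25 | triol phosphono lactone | CCOP(=O)(OCC)C1C(=O)O[C@@H]2C[C@@](O)(CO)[C@@H](O)C[C@H]3O[C@@]3(C)C[C@@H](OC(=O)/C(C)=C\C)[C@@H]12 | intermediate
26 | CNP0307250.1 | C=C1C(=O)O[C@@H]2C[C@@](O)(CO)[C@@H](O)C[C@H]3O[C@@]3(C)C[C@@H](OC(=O)/C(C)=C\C)[C@@H]12 | target

Total step count: 19. Longest linear sequence: 19 steps from tropone.

**Steps most likely to fail**

Step 6.
- What may go wrong: slow addition of the peracid to the hindered bridge carbonyl, loss of selectivity between the two bridgeheads in the migration, or competing epoxidation of C5=C6.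
- Fallback, from 4, rejoining at 9: the bridge is oxidised before the diene is touched, and the choice between the two nearly mirror-related bridgeheads is handed to an enzyme.
- A Baeyer–Villiger monooxygenase of the cyclohexanone monooxygenase family is used (whole cells, air, glucose for cofactor recycling, pH 7–8). This catalyst class is known to desymmetrise bicyclic ketones and to leave C=C bonds and oxiranes alone.
- A panel is screened for the variant that moves C8 and converts 4 into the dienyl lactone F1.
- Jacobsen–Katsuki epoxidation as in step 3, now reinforced by the allylic C8 acyloxy group that deactivates C6=C7, gives the vinyl oxirane lactone F2.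
- The Tsuji–Trost reaction with 6 as in step 4, on the wider two-atom-bridged frame, gives the allylic alcohol lactone F3, and Et3SiCl/imidazole gives 9.

Step 4.
- What may go wrong: zerovalent palladium may fail to reach the concave face for ionisation, or the carbanion may attack C5 in place of C7.
- Fallback, from 5, rejoining at 8: C7–C11 is made by a [3,3] shift on the open top face, so no metal is needed on the concave face.
- LiBr/AcOH in THF opens the oxirane at allylic C5 with inversion to the bromohydrin F4.
- Caesium diethylphosphonoacetate in DMF displaces the allylic bromide from the top face (second inversion) to give the C5 phosphonoacetate F5.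
- Et3SiCl/imidazole gives the C4 silyl ether F6.
- Ireland–Claisen rearrangement (LiHMDS, Me3SiCl, THF, −78 °C to reflux) carries the acetate carbon suprafacially from O5 to C7 and gives, after work-up, the side-chain acid F7.
- EtI and K2CO3 in DMF give 8.

Step 2.
- What may go wrong: too small a rate difference between the two enantiomers toward the chiral dioxirane, so enantiomeric purity is lost.
- Fallback, from 3, rejoining at 4: the enantiomers are separated physically by preparative chromatography with supercritical CO2 on an amylose carbamate chiral phase, which gives the enantiopure trienone F8.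
- One equivalent of mCPBA (NaHCO3, CH2Cl2, 0 °C) then epoxidises the trisubstituted alkene from the open face of ring A to give 4.

**Further compounds**
F1 | step 6 | dienyl lactone (C8–O–C(=O)–C3, diene and 1,10-oxirane intact) | C=1C=C[C@@H](C(=O)O2)C[C@H]3O[C@@]3(C)C[C@@H]2C=1
F2 | step 6 | vinyl oxirane lactone (C4–C5 oxirane on top face) | C=1[C@H]4O[C@H]4[C@@H](C(=O)O2)C[C@H]3O[C@@]3(C)C[C@@H]2C=1
F3 | step 6 | allylic alcohol lactone (C4–OH and C7 side chain on top face) | CCOC(=O)C(P(=O)(OCC)OCC)[C@H]1/C=C\[C@@H](O)[C@@H](C(=O)O2)C[C@H]3O[C@@]3(C)C[C@@H]21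
F4 | step 4 | bromohydrin (C5–Br bottom, C4–OH top) | C=1[C@H](Br)[C@@H](O)[C@@H](C2=O)C[C@H]3O[C@@]3(C)C[C@@H]2C=1
F5 | step 4 | C5 diethylphosphonoacetate (C5–O top, C4–OH top) | C=1[C@@H](OC(=O)CP(=O)(OCC)OCC)[C@@H](O)[C@@H](C2=O)C[C@H]3O[C@@]3(C)C[C@@H]2C=1
F6 | step 4 | C4 triethylsilyl ether of F5 | C=1[C@@H](OC(=O)CP(=O)(OCC)OCC)[C@@H](O[Si](CC)(CC)CC)[C@@H](C2=O)C[C@H]3O[C@@]3(C)C[C@@H]2C=1
F7 | step 4 | side-chain acid (C7–CH[P(O)(OEt)2]CO2H top, C4–OTES top) | OC(=O)C(P(=O)(OCC)OCC)[C@H]1/C=C\[C@@H](O[Si](CC)(CC)CC)[C@@H](C2=O)C[C@H]3O[C@@]3(C)C[C@@H]21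
F8 | step 2 | enantiopure 8-methylbicyclo[4.4.1]undeca-2,4,8-trien-11-one | C=1C=C[C@@H](C2=O)CC=C(C)C[C@@H]2C=1
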